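**Retrosynthetic overview**
1. Target 19 ⇒ hydroxyquinone 18 + allylic pivalate 15, joined by Pd-catalysed C-allylation at the only free quinone carbon; the quinone ring comes ready-made from orcinol.
2. 15 ⇒ keto aldehyde 10 + an (E)-alkenylzinc made from but-2-ynyl pivalate 12; syn-hydrometalation fixes the E-alkene and a chiral ligand sets the carbinol.
3. 10 ⇒ acyclic enol 8 by an intramolecular de Mayo reaction: one irradiation closes the cyclohexanone ring and a fused cyclobutane together, and retro-aldol opening of the cyclobutane leaves CH2CHO on the new quaternary carbon.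
4. 8 ⇒ (S)-limonene 1, which supplies the ring C-4 methyl stereocentre, by ring cleavage, loss of one carbon, formylation and C-methylation.
5. Ring order: cyclohexanone ring with its transient cyclobutane in step 5; the six-membered quinone ring is never built, only oxidised (step 9).

Assumption: 1, 11, 16 and all named reagents and ligands are bought; 10 is carried as a C-2 epimer mixture that step 7 equilibrates.

**Step 1**
Reactants: 1 (S)-(−)-limonene
Product: 4 (3S)-6-oxo-3-(prop-1-en-2-yl)heptanoic acid, via limonene 1,2-ozonide 2 (not isolated), via keto aldehyde 3 (not isolated)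
Conditions: O3 (1.0 equiv), CH2Cl2, −78 °C; PPh3, −78 → 23 °C; then NaClO2, NaH2PO4, 2-methylbut-2-ene, t-BuOH/H2O, 0 → 23 °C
Reagents that add atoms: ozone ([O-][O+]=O); sodium chlorite ([Na+].[O-]Cl=O)
Why: Chemoselective ozonolysis of the more electron-rich trisubstituted ring alkene (one equivalent of ozone spares the isopropenyl group) followed by Pinnick oxidation of the aldehyde; the stereocentre is not touched.

**Step 2**
Reactants: 4 (3S)-6-oxo-3-(prop-1-en-2-yl)heptanoic acid
Product: 5 (5R)-5,6-dimethylhept-6-en-2-one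
Conditions: Mes-Acr-Ph+ BF4− (5 mol %), (PhS)2 (10 mol %), i-Pr2NEt (20 mol %), CF3CH2OH, 450 nm LEDs, 23 °C
Reagents that add atoms: none
Why: Acridinium photoredox hydrodecarboxylation turns CH2CO2H into the methyl group (carboxylate oxidation, CO2 loss, H-atom transfer from thiophenol faster than homoallyl rearrangement); the centre is unchanged in space and becomes R only through CIP priorities.

**Step 3**
Reactants: 5 (5R)-5,6-dimethylhept-6-en-2-one
Product: 7 (1Z,6R)-1-hydroxy-6,7-dimethylocta-1,7-dien-3-one, via lithium enolate 6 (not isolated)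
Conditions: LDA, THF, −78 °C; HCO2CH2CF3, −78 °C; aq HCl
Reagents that add atoms: 2,2,2-trifluoroethyl formate (O=COCC(F)(F)F)
Why: Kinetic deprotonation at the methyl group and Claisen-type formylation of the terminal enolate with the reactive trifluoroethyl formate give the hydroxymethylene ketone regioselectively.

**Step 4**
Reactants: 7 (1Z,6R)-1-hydroxy-6,7-dimethylocta-1,7-dien-3-one
Product: 8 (1Z,6R)-1-hydroxy-2,6,7-trimethylocta-1,7-dien-3-one
Conditions: MeI (1.05 equiv), K2CO3, acetone, 23 °C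
Reagents that add atoms: iodomethane (CI)
Why: C-alkylation of the 1,3-dicarbonyl enolate by the soft electrophile puts the methyl on the central carbon, and the product re-enolises toward the aldehyde (chelated hydroxymethylene ketone).

**Step 5**
Reactants: 8 (1Z,6R)-1-hydroxy-2,6,7-trimethylocta-1,7-dien-3-one
Product: 10 2-[(1S,6R)-1,2,6-trimethyl-3-oxocyclohexyl]acetaldehyde, via cyclobutanol photoadduct 9 (not isolated)
Conditions: hν (300 nm, Pyrex), degassed cyclohexane (5 mM), 23 °C
Reagents that add atoms: none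
Why: Intramolecular de Mayo reaction: the excited O=C–C=C–OH unit adds to the tethered alkene (C2–C7 then C1–C8), closing the cyclohexanone and a cis-fused cyclobutane together, and the β-hydroxy ketone 9 opens at once by retro-aldol cleavage of C1–C8; a chair closure with the C-6 methyl equatorial and the exocyclic CH2 anti to it should place the new quaternary methyl cis to that methyl, while C-2 of 10 is formed as an epimer mixture.

**Step 6**
Reactants: 11 but-2-yn-1-ol
Product: 12 but-2-yn-1-yl pivalate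
Conditions: PivCl, pyridine, DMAP (cat.), CH2Cl2, 0 → 23 °C
Reagents that add atoms: pivaloyl chloride (CC(C)(C)C(Cl)=O)
Why: DMAP-catalysed acylation; the pivalate survives the organometallic step and is the leaving group in step 10.

**Step 7**
Reactants: 10 2-[(1S,6R)-1,2,6-trimethyl-3-oxocyclohexyl]acetaldehyde; 12 but-2-yn-1-yl pivalate
Product: 15 (2E,4S)-4-hydroxy-3-methyl-5-[(1S,2R,6R)-1,2,6-trimethyl-3-oxocyclohexyl]pent-2-en-1-yl pivalate, via alkenylzirconocene 13 (not isolated), via alkenylmethylzinc 14 (not isolated)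
Conditions: 12, Cp2Zr(H)Cl, CH2Cl2, 23 °C; Me2Zn, PhMe, −65 °C; (+)-MIB (10 mol %), then 10, −30 → 0 °C; aq NH4Cl; then DBU (0.2 equiv), PhMe, 40 °C
Reagents that add atoms: none
Why: Hydrozirconation–zinc transmetalation–amino-alcohol-catalysed alkenylzinc addition: syn Zr–H addition with Zr at the methyl-bearing carbon gives the E-alkenyl metal, the MIB–zinc catalyst (enantiomer chosen for Re-face attack) sets 4S at the aldehyde while ketone and ester are inert, and DBU equilibrates ring C-2 to the more stable equatorial methyl (2R, estimated 4–5:1, minor epimer separated and recycled).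

**Step 8**
Reactants: 16 orcinol
Product: 17 4-chloro-5-methylbenzene-1,3-diol
Conditions: SO2Cl2 (1.0 equiv), Et2O, 0 °C
Reagents that add atoms: sulfuryl chloride (ClS(Cl)(=O)=O)
Why: Electrophilic aromatic chlorination ortho/para to the two hydroxyls goes mainly to C-4 (C-2 between the hydroxyls is more hindered).

**Step 9**
Reactants: 17 4-chloro-5-methylbenzene-1,3-diol
Product: 18 5-chloro-2-hydroxy-6-methylcyclohexa-2,5-diene-1,4-dione
Conditions: (KSO3)2NO (2.2 equiv), KH2PO4 buffer, acetone/H2O, 0 → 23 °C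
Reagents that add atoms: Fremy's salt, potassium nitrosodisulfonate ([K+].[K+].[O]N(S(=O)(=O)[O-])S(=O)(=O)[O-])
Why: Teuber oxidation: the phenoxyl radical is oxygenated at the only free para position (C-6), giving the 2-hydroxy-1,4-quinone with chlorine and methyl in the target arrangement.

**Step 10**
Reactants: 15 (2E,4S)-4-hydroxy-3-methyl-5-[(1S,2R,6R)-1,2,6-trimethyl-3-oxocyclohexyl]pent-2-en-1-yl pivalate; 18 5-chloro-2-hydroxy-6-methylcyclohexa-2,5-diene-1,4-dione
Product: 19 5-chloro-2-hydroxy-3-{(2E,4S)-4-hydroxy-3-methyl-5-[(1S,2R,6R)-1,2,6-trimethyl-3-oxocyclohexyl]pent-2-en-1-yl}-6-methylcyclohexa-2,5-diene-1,4-dione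
Conditions: Pd2(dba)3 (2.5 mol %), dppf (6 mol %), THF, 50 °C
Reagents that add atoms: none
Why: Tsuji–Trost allylic alkylation: Pd(0) ionises the primary allylic pivalate and the soft vinylogous-acid anion of 18 (as with lawsone or 4-hydroxycoumarin) attacks the unhindered CH2 terminus through its only nucleophilic carbon, C-3; the syn π-allyl keeps the E geometry and no stereocentre is touched.

**Compound list**
1 | (S)-(−)-limonene, (4S)-1-methyl-4-(prop-1-en-2-yl)cyclohex-1-ene | CC1=CC[C@H](CC1)C(C)=C | starting material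
2 | limonene 1,2-ozonide, (4S)-1-methyl-4-(prop-1-en-2-yl)-7,8,9-trioxabicyclo[4.2.1]nonane (bridgehead diastereomers) | CC12CC[C@H](C(C)=C)CC(OO1)O2 | intermediate
3 | (3S)-6-oxo-3-(prop-1-en-2-yl)heptanal | CC(=O)CC[C@@H](CC=O)C(C)=C | intermediate
4 | (3S)-6-oxo-3-(prop-1-en-2-yl)heptanoic acid | CC(=O)CC[C@@H](CC(=O)O)C(C)=C | intermediate
5 | (5R)-5,6-dimethylhept-6-en-2-one | CC(=O)CC[C@@H](C)C(C)=C | intermediate
6 | lithium (5R)-5,6-dimethylhepta-1,6-dien-2-olate | [Li]OC(=C)CC[C@@H](C)C(C)=C | intermediate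
7 | (1Z,6R)-1-hydroxy-6,7-dimethylocta-1,7-dien-3-one (enol of the 3-oxo aldehyde) | O/C=C\C(=O)CC[C@@H](C)C(C)=C | intermediate
8 | (1Z,6R)-1-hydroxy-2,6,7-trimethylocta-1,7-dien-3-one | O/C=C(/C)C(=O)CC[C@@H](C)C(C)=C | intermediate
9 | (1R,5R,6S)-8-hydroxy-1,5,6-trimethylbicyclo[4.2.0]octan-2-one (C-8 epimers) | O=C1CC[C@@H](C)[C@]2(C)CC(O)[C@]12C | intermediate
10 | 2-[(1S,6R)-1,2,6-trimethyl-3-oxocyclohexyl]acetaldehyde (C-2 epimers) | O=CC[C@@]1(C)[C@H](C)CCC(=O)C1C | intermediate
11 | but-2-yn-1-ol | CC#CCO | starting material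
12 | but-2-yn-1-yl pivalate | CC#CCOC(=O)C(C)(C)C | intermediate
13 | chlorido[(2E)-4-(pivaloyloxy)but-2-en-2-yl]zirconocene | C/C(=C\COC(=O)C(C)(C)C)[Zr](Cl)(C1C=CC=C1)C1C=CC=C1 | intermediate
14 | methyl[(2E)-4-(pivaloyloxy)but-2-en-2-yl]zinc | C/C(=C\COC(=O)C(C)(C)C)[Zn]C | intermediate
15 | (2E,4S)-4-hydroxy-3-methyl-5-[(1S,2R,6R)-1,2,6-trimethyl-3-oxocyclohexyl]pent-2-en-1-yl pivalate | CC(C)(C)C(=O)OC/C=C(\C)[C@@H](O)C[C@@]1(C)[C@H](C)CCC(=O)[C@@H]1C | intermediate
16 | orcinol, 5-methylbenzene-1,3-diol | Cc1cc(O)cc(O)c1 | starting material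
17 | 4-chloro-5-methylbenzene-1,3-diol | Cc1cc(O)cc(O)c1Cl | intermediate
18 | 5-chloro-2-hydroxy-6-methylcyclohexa-2,5-diene-1,4-dione | CC1=C(Cl)C(=O)C=C(O)C1=O | intermediate
19 | 5-chloro-2-hydroxy-3-{(2E,4S)-4-hydroxy-3-methyl-5-[(1S,2R,6R)-1,2,6-trimethyl-3-oxocyclohexyl]pent-2-en-1-yl}-6-methylcyclohexa-2,5-diene-1,4-dione | CC1=C(Cl)C(=O)C(C/C=C(\C)[C@@H](O)C[C@@]2(C)[C@H](C)CCC(=O)[C@@H]2C)=C(O)C1=O | target

**Total step count:** 10. **Longest linear sequence:** 7 (steps 1, 2, 3, 4, 5, 7, 10).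

**Steps most likely to fail**

Step 5 (photochemical ring formation). The enol can react through its other tautomer and close a five-membered ring instead, it can give the crossed adduct, or it can add with poor facial control at the quaternary carbon. The fallback sets out from 8 and returns at 10. Acetylation of 8 (AcCl, pyridine) gives the enol acetate (6R)-2,6,7-trimethyl-3-oxoocta-1,7-dien-1-yl acetate F1, whose chromophore is locked as the C-3 enone. Irradiation at 350 nm in MeCN gives the isolable photoadduct (1R,5R,6S)-1,5,6-trimethyl-2-oxobicyclo[4.2.0]octan-8-yl acetate F2, and diastereomers at the quaternary carbon are separated here. K2CO3 in MeOH then removes the acetate and triggers the retro-aldol to 10.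

Step 7 (carbinol configuration and alkenyl-metal regiochemistry). Ligand control on an unbranched aldehyde in the presence of zirconium salts may be modest. The fallback sets out from 12 and 10 and returns at 15. Hydrozirconation of 12 followed by I2 gives (2E)-3-iodobut-2-en-1-yl pivalate F3. A Nozaki–Hiyama–Kishi coupling with 10 (CrCl2, cat. NiCl2, DMF) gives 15 together with its carbinol epimer (2E,4R)-4-hydroxy-3-methyl-5-[(1S,2R,6R)-1,2,6-trimethyl-3-oxocyclohexyl]pent-2-en-1-yl pivalate F4. Dess–Martin oxidation of the mixture gives the enone (2E)-3-methyl-4-oxo-5-[(1S,2R,6R)-1,2,6-trimethyl-3-oxocyclohexyl]pent-2-en-1-yl pivalate F5. (R)-Me-CBS with catecholborane at −78 °C reduces the enone carbonyl in preference to the hindered ring ketone and gives 15.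

Step 10 (Pd coupling with a chloro-hydroxyquinone). The quinone may oxidise Pd(0), and the phosphine or Pd may attack the C–Cl position. The fallback sets out from 17 and 10 and returns at 19, carrying the ring as a protected resorcinol and oxidising last. MOMCl with i-Pr2NEt converts 17 into 2-chloro-1,5-bis(methoxymethoxy)-3-methylbenzene F6. Lithiation between the two MOM ethers (n-BuLi, then CuBr·SMe2) and 1-bromobut-2-yne give 2-(but-2-yn-1-yl)-4-chloro-1,3-bis(methoxymethoxy)-5-methylbenzene F7. The step-7 protocol with 10 (Cp2Zr(H)Cl, Me2Zn, (+)-MIB, then DBU) gives (2R,3S,4R)-3-{(2S,3E)-5-[3-chloro-2,6-bis(methoxymethoxy)-4-methylphenyl]-2-hydroxy-3-methylpent-3-en-1-yl}-2,3,4-trimethylcyclohexan-1-one F8. PPTS in MeOH at 50 °C frees the resorcinol (2R,3S,4R)-3-[(2S,3E)-5-(3-chloro-2,6-dihydroxy-4-methylphenyl)-2-hydroxy-3-methylpent-3-en-1-yl]-2,3,4-trimethylcyclohexan-1-one F9. Fremy's salt, as in step 9, oxidises F9 at the free para position to 19.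

**Further compounds**
F1 | step 5 | (6R)-2,6,7-trimethyl-3-oxoocta-1,7-dien-1-yl acetate (E/Z mixture) | CC(=O)OC=C(C)C(=O)CC[C@@H](C)C(C)=C
F2 | step 5 | (1R,5R,6S)-1,5,6-trimethyl-2-oxobicyclo[4.2.0]octan-8-yl acetate (C-8 epimers) | O=C1CC[C@@H](C)[C@]2(C)CC(OC(C)=O)[C@]12C
F3 | step 7 | (2E)-3-iodobut-2-en-1-yl pivalate | C/C(I)=C\COC(=O)C(C)(C)C
F4 | step 7 | (2E,4R)-4-hydroxy-3-methyl-5-[(1S,2R,6R)-1,2,6-trimethyl-3-oxocyclohexyl]pent-2-en-1-yl pivalate | CC(C)(C)C(=O)OC/C=C(\C)[C@H](O)C[C@@]1(C)[C@H](C)CCC(=O)[C@@H]1C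
F5 | step 7 | (2E)-3-methyl-4-oxo-5-[(1S,2R,6R)-1,2,6-trimethyl-3-oxocyclohexyl]pent-2-en-1-yl pivalate | CC(C)(C)C(=O)OC/C=C(\C)C(=O)C[C@@]1(C)[C@H](C)CCC(=O)[C@@H]1C
F6 | step 10 | 2-chloro-1,5-bis(methoxymethoxy)-3-methylbenzene | Cc1cc(OCOC)cc(OCOC)c1Cl
F7 | step 10 | 2-(but-2-yn-1-yl)-4-chloro-1,3-bis(methoxymethoxy)-5-methylbenzene | CC#CCc1c(OCOC)cc(C)c(Cl)c1OCOC
F8 | step 10 | (2R,3S,4R)-3-{(2S,3E)-5-[3-chloro-2,6-bis(methoxymethoxy)-4-methylphenyl]-2-hydroxy-3-methylpent-3-en-1-yl}-2,3,4-trimethylcyclohexan-1-one | COCOc1cc(C)c(Cl)c(OCOC)c1C/C=C(\C)[C@@H](O)C[C@@]2(C)[C@H](C)CCC(=O)[C@@H]2C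
F9 | step 10 | (2R,3S,4R)-3-[(2S,3E)-5-(3-chloro-2,6-dihydroxy-4-methylphenyl)-2-hydroxy-3-methylpent-3-en-1-yl]-2,3,4-trimethylcyclohexan-1-one | Cc1cc(O)c(C/C=C(\C)[C@@H](O)C[C@@]2(C)[C@H](C)CCC(=O)[C@@H]2C)c(O)c1Cl
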